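**Retrosynthetic overview**
- Feature: N1, C2(Br), C3(Br), C3a and C7a form a 4,5-dibromopyrrole whose only unsubstituted ring carbon is C3a. The benzene ring (C4–C7) is therefore built last onto a purchased pyrrole ring, with the C4 and C6 bromines already on the incoming four-carbon chain.
- Key disconnection C3a–C4: 6-endo-dig cycloisomerisation of an N-protected (E)-2,4-dibromobut-1-en-3-ynyl pyrrole under InCl3, followed by N-deprotection.
- The bromoenyne comes from a 1,1-dibromodiene by loss of HBr, the diene from an (E)-α-bromoenal by dibromo-olefination, and the enal from an (E)-α-bromoacrylate by reduction and oxidation.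
- The (E)-α-bromoacrylate comes from N-protected 4,5-dibromopyrrole-2-carbaldehyde by an E-selective bromo-Horner–Wadsworth–Emmons reaction; the bromophosphonate is made from the Still–Gennari reagent.
- Ring order: pyrrole ring (purchased), then benzene ring (key step).

Key step: step 9

Remark on the chemistry: SEM denotes 2-(trimethylsilyl)ethoxymethyl. The α-bromo Still–Gennari phosphonate is assumed not to be purchasable and is made in two steps from the commercial parent reagent. Nitrogen is carried as N-SEM so that it cannot act as a nucleophile (lactam or indolizine formation) and the pyrrole stays electron-rich.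

**Route**

Step 1
Reactants: 1 4,5-dibromo-1H-pyrrole-2-carbaldehyde; 2 2-(trimethylsilyl)ethoxymethyl chloride (SEMCl)
Product: 4 4,5-dibromo-1-SEM-1H-pyrrole-2-carbaldehyde, via sodium pyrrolide 3 (not isolated)
Conditions: NaH, DMF, 0 °C; then SEMCl, 0 °C to 20 °C
Reagents that add atoms: 2-(trimethylsilyl)ethoxymethyl chloride, C[Si](C)(C)CCOCCl
Why: N-alkylation of the formyl-stabilised pyrrolide (SN2 at the chloromethyl ether) should be clean, and the SEM group blocks nitrogen as a nucleophile in the later steps without withdrawing electron density from the ring.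

Step 2
Reactants: 5 methyl 2-[bis(2,2,2-trifluoroethoxy)phosphoryl]acetate (Still–Gennari reagent)
Product: 6 methyl 2,2-dibromo-2-[bis(2,2,2-trifluoroethoxy)phosphoryl]acetate
Conditions: Br2, NaOH, H2O, 0 °C (NaOBr formed in situ), short contact time
Reagents that add atoms: bromine, BrBr
Why: Electrophilic α-bromination of the phosphonoacetate enolate by hypobromite replaces both acidic hydrogens, and exhaustive bromination avoids the mono/di mixtures expected from a direct monobromination.

Step 3
Reactants: 6 methyl 2,2-dibromo-2-[bis(2,2,2-trifluoroethoxy)phosphoryl]acetate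
Product: 7 methyl 2-bromo-2-[bis(2,2,2-trifluoroethoxy)phosphoryl]acetate (racemic)
Conditions: SnCl2·2H2O, EtOH/H2O, 0 °C
Reagents that add atoms: none
Why: Divalent tin removes one bromine of the gem-dibromide as positive halogen and the stabilised carbanion is protonated by the solvent (reductive monodebromination); the new centre is racemic and becomes trigonal in step 4.

Step 4
Reactants: 4 4,5-dibromo-1-SEM-1H-pyrrole-2-carbaldehyde; 7 methyl 2-bromo-2-[bis(2,2,2-trifluoroethoxy)phosphoryl]acetate
Product: 8 methyl (2E)-2-bromo-3-(4,5-dibromo-1-SEM-1H-pyrrol-2-yl)prop-2-enoate (pyrrolyl cis to the ester, trans to bromine)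
Conditions: KOt-Bu, 18-crown-6, THF, −78 °C; then 4, −78 °C
Reagents that add atoms: 7 methyl 2-bromo-2-[bis(2,2,2-trifluoroethoxy)phosphoryl]acetate, COC(=O)C(Br)P(=O)(OCC(F)(F)F)OCC(F)(F)F
Why: Horner–Wadsworth–Emmons olefination with a bis(trifluoroethyl) phosphonate (Still–Gennari-type kinetic control, fast irreversible elimination) should place the pyrrolyl group cis to the ester and trans to bromine, which is the E geometry that later holds the alkyne beside the free pyrrole carbon; N-SEM prevents pyrrole deprotonation and lactamisation of the cis ester onto nitrogen.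

Step 5
Reactants: 8 methyl (2E)-2-bromo-3-(4,5-dibromo-1-SEM-1H-pyrrol-2-yl)prop-2-enoate
Product: 9 (2E)-2-bromo-3-(4,5-dibromo-1-SEM-1H-pyrrol-2-yl)prop-2-en-1-ol
Conditions: i-Bu2AlH, CH2Cl2, −78 °C; aqueous KNaC4H4O6 (potassium sodium tartrate) work-up
Reagents that add atoms: none
Why: 1,2-Reduction of the conjugated ester by the aluminium hydride at low temperature gives the allylic alcohol and should leave the vinyl and aryl C–Br bonds and the alkene geometry untouched.

Step 6
Reactants: 9 (2E)-2-bromo-3-(4,5-dibromo-1-SEM-1H-pyrrol-2-yl)prop-2-en-1-ol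
Product: 10 (2E)-2-bromo-3-(4,5-dibromo-1-SEM-1H-pyrrol-2-yl)prop-2-enal
Conditions: Dess–Martin periodinane, NaHCO3, CH2Cl2, 0 °C, in the dark; used at once
Reagents that add atoms: none
Why: Dess–Martin oxidation under buffered, non-nucleophilic conditions gives the enal without acid, base or nucleophile that could isomerise the less stable E geometry.

Step 7
Reactants: 10 (2E)-2-bromo-3-(4,5-dibromo-1-SEM-1H-pyrrol-2-yl)prop-2-enal; 11 carbon tetrabromide
Product: 12 2,3-dibromo-5-[(1E)-2,4,4-tribromobuta-1,3-dien-1-yl]-1-SEM-1H-pyrrole
Conditions: CBr4, PPh3, Zn, CH2Cl2, 20 °C (ylide pre-formed); then 10, 0 °C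
Reagents that add atoms: carbon tetrabromide, BrC(Br)(Br)Br
Why: Ramirez dibromo-olefination (Wittig reaction of Ph3P=CBr2, first stage of the Corey–Fuchs sequence) turns the aldehyde into the 1,1-dibromoalkene that carries C4 and its bromine, and pre-forming the ylide with zinc keeps free PPh3 low so that conjugate addition to the enal is limited.

Step 8
Reactants: 12 2,3-dibromo-5-[(1E)-2,4,4-tribromobuta-1,3-dien-1-yl]-1-SEM-1H-pyrrole
Product: 13 2,3-dibromo-5-[(1E)-2,4-dibromobut-1-en-3-yn-1-yl]-1-SEM-1H-pyrrole
Conditions: DBU, DMSO, 20 °C
Reagents that add atoms: none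
Why: Anti E2 dehydrobromination of a conjugated 1,1-dibromoalkene by DBU gives the 1-bromoalkyne directly, the internal vinylic bromide is spared because its only β-hydrogen is cis to it, and no electrophilic bromine source meets the free pyrrole C–H needed in step 9.

Step 9
Reactants: 13 2,3-dibromo-5-[(1E)-2,4-dibromobut-1-en-3-yn-1-yl]-1-SEM-1H-pyrrole
Product: 14 2,3,4,6-tetrabromo-1-SEM-1H-indole
Conditions: InCl3 (10 mol%), toluene, 80 °C
Reagents that add atoms: none
Why: InCl3 binds the bromoalkyne as a π-acid, the single unsubstituted pyrrole carbon attacks the bromine-bearing alkyne terminus to form C3a–C4, loss of the ring proton restores the pyrrole and protodemetalation of the vinylindium puts hydrogen on C5. The closest known reaction type is the InCl3-catalysed 6-endo-dig hydroarylation of 1-haloalkynes tethered to arenes and heteroarenes, in which the halide stays on the attacked carbon, together with the π-acid cycloisomerisation of 2-enynyl pyrroles and indoles to indoles and carbazoles. The benzene ring closes in the 6-endo-dig mode; the 5-exo alternative would give a strained bicycle with an exocyclic bromomethylene and is not expected. No stereocentre is formed. The step needs carbon attack without 1,2-bromine migration: InCl3 is chosen because AuCl would pass through a vinylidene and deliver bromine to C5, the N-SEM group removes nitrogen as a competing nucleophile and disfavours the conformer with the alkyne near nitrogen, every other pyrrole carbon is blocked, and the E alkene holds the alkyne over the free carbon. The reaction is an isomerisation, so all four bromines arrive with 13 and the aromatic product is a thermodynamic sink.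

Step 10
Reactants: 14 2,3,4,6-tetrabromo-1-SEM-1H-indole
Product: 16 2,3,4,6-tetrabromo-1H-indole, via tetrabutylammonium tetrabromoindolide 15 (not isolated)
Conditions: Bu4NF, THF, 60 °C; then aqueous NH4Cl
Reagents that add atoms: none
Why: Fluoride attacks silicon and the SEM group fragments to Me3SiF, ethene and formaldehyde (fluoride-induced β-elimination); the tetrabrominated indolide is a good leaving group, is protonated on work-up, and its C–Br bonds should be inert to fluoride.

**Compound list**

1 | 4,5-dibromo-1H-pyrrole-2-carbaldehyde | O=Cc1cc(Br)c(Br)[nH]1 | starting material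
2 | 2-(trimethylsilyl)ethoxymethyl chloride (SEMCl) | C[Si](C)(C)CCOCCl | starting material
3 | sodium 2,3-dibromo-5-formylpyrrol-1-ide | [Na+].O=Cc1cc(Br)c(Br)[n-]1 | intermediate
4 | 4,5-dibromo-1-{[2-(trimethylsilyl)ethoxy]methyl}-1H-pyrrole-2-carbaldehyde | O=Cc1cc(Br)c(Br)n1COCC[Si](C)(C)C | intermediate
5 | methyl 2-[bis(2,2,2-trifluoroethoxy)phosphoryl]acetate | COC(=O)CP(=O)(OCC(F)(F)F)OCC(F)(F)F | starting material
6 | methyl 2,2-dibromo-2-[bis(2,2,2-trifluoroethoxy)phosphoryl]acetate | COC(=O)C(Br)(Br)P(=O)(OCC(F)(F)F)OCC(F)(F)F | intermediate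
7 | methyl 2-bromo-2-[bis(2,2,2-trifluoroethoxy)phosphoryl]acetate (racemic) | COC(=O)C(Br)P(=O)(OCC(F)(F)F)OCC(F)(F)F | intermediate
8 | methyl (2E)-2-bromo-3-(4,5-dibromo-1-SEM-1H-pyrrol-2-yl)prop-2-enoate | COC(=O)/C(Br)=C\c1cc(Br)c(Br)n1COCC[Si](C)(C)C | intermediate
9 | (2E)-2-bromo-3-(4,5-dibromo-1-SEM-1H-pyrrol-2-yl)prop-2-en-1-ol | OC/C(Br)=C\c1cc(Br)c(Br)n1COCC[Si](C)(C)C | intermediate
10 | (2E)-2-bromo-3-(4,5-dibromo-1-SEM-1H-pyrrol-2-yl)prop-2-enal | O=C/C(Br)=C\c1cc(Br)c(Br)n1COCC[Si](C)(C)C | intermediate
11 | carbon tetrabromide | BrC(Br)(Br)Br | starting material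
12 | 2,3-dibromo-5-[(1E)-2,4,4-tribromobuta-1,3-dien-1-yl]-1-SEM-1H-pyrrole | BrC(Br)=C/C(Br)=C\c1cc(Br)c(Br)n1COCC[Si](C)(C)C | intermediate
13 | 2,3-dibromo-5-[(1E)-2,4-dibromobut-1-en-3-yn-1-yl]-1-SEM-1H-pyrrole | BrC#C/C(Br)=C\c1cc(Br)c(Br)n1COCC[Si](C)(C)C | intermediate
14 | 2,3,4,6-tetrabromo-1-{[2-(trimethylsilyl)ethoxy]methyl}-1H-indole | Brc1cc(Br)c2c(Br)c(Br)n(COCC[Si](C)(C)C)c2c1 | intermediate
15 | tetrabutylammonium 2,3,4,6-tetrabromoindol-1-ide | CCCC[N+](CCCC)(CCCC)CCCC.Brc1cc(Br)c2c(Br)c(Br)[n-]c2c1 | intermediate
16 | 2,3,4,6-tetrabromo-1H-indole | Brc1cc(Br)c2c(Br)c(Br)[nH]c2c1 | target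

**Step count**

Total steps: 10 (eight on the main line from 1, two for the phosphonate branch).
Longest linear sequence: 9 steps (from 5 through steps 2, 3 and 4 to 10).

**Steps most likely to fail**

Step 9 (key step). The attacking pyrrole carbon sits next to a C–Br carbon and the ring carries two bromines, so ring closure may be slower than oligomerisation or hydrolysis of the Lewis-acid-bound bromoalkyne. Bromine may also shift during activation and give the 5-bromo pattern, or the SEM group may be lost under the Lewis acid. The fallback replaces metal-catalysed alkyne activation by a pericyclic closure and sets out from dibromodiene 12, skipping step 8. Compound 12 already contains the cis-triene made of the pyrrole C4=C5 bond, the bromoalkene and the dibromovinyl group. Heating 12 in o-dichlorobenzene at 160–180 °C with 2,6-lutidine should bring about a disrotatory 6π-electrocyclisation to 2,3,4,4,6-pentabromo-1-SEM-3a,4-dihydro-1H-indole F1. Loss of HBr across C3a–C4 should then aromatise F1 to 14, where the fallback rejoins the route before step 10. One terminal bromine must turn inward in the closure, so the temperature required may be high.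

Step 4. The aldehyde is a hindered vinylogous formamide, so addition may be slow and the kinetic selectivity for the E alkene may erode, giving the isomer with the pyrrole trans to the ester, which cannot cyclise later. The fallback sets the geometry by a syn addition to an alkyne instead of by olefination and sets out from aldehyde 4.
- Ohira–Bestmann homologation (dimethyl (1-diazo-2-oxopropyl)phosphonate, K2CO3, MeOH, 20 °C) should give 2,3-dibromo-5-ethynyl-1-SEM-1H-pyrrole F2.
- Deprotonation with LiN(SiMe3)2 in THF at −78 °C and trapping with methyl chloroformate should give methyl 3-(4,5-dibromo-1-SEM-1H-pyrrol-2-yl)prop-2-ynoate F3.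
- Hydrostannation with Bu3SnH and catalytic Pd(PPh3)4 in THF at 0 °C adds hydrogen and tin syn, with tin α to the ester, and should give methyl (2E)-3-(4,5-dibromo-1-SEM-1H-pyrrol-2-yl)-2-(tributylstannyl)prop-2-enoate F4. Insertion of zerovalent palladium into the aryl C–Br bonds should be slow at this temperature.
- Bromodestannylation with one equivalent of Br2 in CH2Cl2 at −78 °C proceeds with retention and should give 8, where the fallback rejoins the route before step 5.

Step 7. The enal 10 holds the pyrrole cis to the formyl group, which is the less stable geometry. Reversible conjugate addition of PPh3, or the zinc salts, may scramble the alkene before olefination, and the electron-rich enal may react sluggishly with the ylide. The fallback builds the alkyne by a one-carbon homologation that uses no phosphine and sets out from 10. Colvin homologation with Me3SiC(Li)N2 (from Me3SiCHN2 and n-BuLi) in THF at −78 to 0 °C should give 2,3-dibromo-5-[(1E)-2-bromobut-1-en-3-yn-1-yl]-1-SEM-1H-pyrrole F5. Deprotonation of F5 with LiN(SiMe3)2 at −78 °C and quenching the acetylide with N-bromosuccinimide should give 13, where the fallback rejoins the route before step 9; compound 12 and step 8 are bypassed. The acetylide is far more nucleophilic than the pyrrole ring, so ring bromination should not compete at this temperature.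

**Further compounds**

F1 | step 9 | 2,3,4,4,6-pentabromo-1-{[2-(trimethylsilyl)ethoxy]methyl}-3a,4-dihydro-1H-indole | BrC1=C(Br)C2C(Br)(Br)C=C(Br)C=C2N1COCC[Si](C)(C)C
F2 | step 4 | 2,3-dibromo-5-ethynyl-1-{[2-(trimethylsilyl)ethoxy]methyl}-1H-pyrrole | C#Cc1cc(Br)c(Br)n1COCC[Si](C)(C)C
F3 | step 4 | methyl 3-(4,5-dibromo-1-{[2-(trimethylsilyl)ethoxy]methyl}-1H-pyrrol-2-yl)prop-2-ynoate | COC(=O)C#Cc1cc(Br)c(Br)n1COCC[Si](C)(C)C
F4 | step 4 | methyl (2E)-3-(4,5-dibromo-1-{[2-(trimethylsilyl)ethoxy]methyl}-1H-pyrrol-2-yl)-2-(tributylstannyl)prop-2-enoate | COC(=O)/C(=C\c1cc(Br)c(Br)n1COCC[Si](C)(C)C)[Sn](CCCC)(CCCC)CCCC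
F5 | step 7 | 2,3-dibromo-5-[(1E)-2-bromobut-1-en-3-yn-1-yl]-1-{[2-(trimethylsilyl)ethoxy]methyl}-1H-pyrrole | C#C/C(Br)=C\c1cc(Br)c(Br)n1COCC[Si](C)(C)C
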